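The readings come from a simulation with made-up constants; the scatter is artificial.

The eta run, charged like the closed flask east, holds 30.2% of its J as Q at 10.0 min, and that reading gives the quantity to carry: the drain number N, the natural logarithm of one over the share of Q left in a closed flask, here 1.20 (a Damköhler number for the passage of Q into X, and a reading with its scatter). Counting Q as born at the start is fair in eta, because the first reading there gives J a first-order constant k = 2.99 min⁻¹, so that J lasts about 0.334 min, much shorter than the run.

| flask | J | E | D | G | remark | time |
|---|---|---|---|---|---|---|
| eta | 0.15 M | 0.225 M | 0.075 M | 3.8 mM | run made earlier |  |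
| theta | 0.10 M | 0.225 M | 0.075 M | 3.8 mM | run made earlier |  |
| epsilon | 0.22 M | 0.225 M | 0.075 M | 3.8 mM | run made earlier |  |
| gamma | 0.15 M | 0.225 M | 0.075 M | 7.6 mM | run made earlier |  |
| east | 0.15 M | 0.225 M | 0.0750 M | 3.8 mM | a closed flask charged with all of it at once and left for 10 min | 10 min |
| south-west | 0.15 M | 0.225 M | 0.0750 M | 3.8 mM | one stirred flow tank at steady state, fed with the mixture as stated, mean residence time 10 min |  |
| west | 0.15 M (fed, over 5.00 min) | 0.225 M | 0.0750 M | 3.8 mM | a stirred flask in which J is dosed at a steady rate over 5.00 min without added volume, worked up at 10 min | 10 min |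
| south | 0.15 M | 0.225 M (fed, over 5.00 min) | 0.0750 M | 3.8 mM | a stirred flask in which E is dosed at a steady rate over 5.00 min without added volume, worked up at 10 min | 10 min |

- eta (time / min: Q / %, X / %): 0.833: 78.5, 13.2; 2.50: 62.3, 36.7; 5.00: 44.4, 56.3; 8.00: 35.9, 64.9; 10.0: 30.2, 70.1
- theta (time / min: Q / %, X / %): 0.500: 71.1, 6.3; 0.833: 77.3, 13.2; 1.50: 75.8, 26.2; 3.00: 58.2, 41.5; 6.00: 37.5, 62.9
- epsilon (time / min: Q / %, X / %): 0.500: 71.2, 7.0; 0.833: 79.3, 11.7; 1.50: 76.9, 22.4; 3.00: 61.0, 38.6; 6.00: 49.0, 53.8
- gamma (time / min: Q / %, X / %): 0.500: 81.0, 14.7; 0.833: 71.9, 29.4; 1.50: 55.4, 43.8; 3.00: 38.7, 61.5; 6.00: 23.3, 79.3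

(each reading ± 1 percentage point)

- order of the set-ups by the amount of Q at the outlet or at the end, in percent of the J put in, highest first (east / south-west / west / south)
- amount of Q at the outlet or at the end, in percent of the J put in, east
- amount of Q at the outlet or at the end, in percent of the J put in, south-west
- amount of Q at the outlet or at the end, in percent of the J put in, west
- amount of Q at the outlet or at the end, in percent of the J put in, south

- the stated concentrations are those of everything mixed, before any reaction; amounts are the same in each set-up
- steps that have been proposed: J + G -> G + Q; E + G + Q -> G + X; E + D -> Z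
- the feed brings no volume worth counting
- the earlier runs were made in a closed, stirred flask

In a closed flask Q stays for the whole time, so for a first-order passage its share falls as exp(−N), whereas a stirred tank with the same N and the same first-order passage sends some Q out early and keeps one over (one plus N), which is larger for any positive N. The question turned round is how much J the tank south-west must waste for east to catch it. With a share a of J leaving unreacted, the tank keeps (one minus a) over (one plus N), and this sinks to the eta reading at a = 33.6%. The small correction, one over (one plus k times the residence time), comes to 3.24%, less than that. My own reckoning therefore gives south-west 44.0%, on the assumption that the steady E in the tank drains Q as the falling E in eta did.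

The forecast orders the flasks south-west > west > south > east, with east 30.5%, south-west 44%, west 40% and south 36%, and says of west “because Q forms late, after D has eaten some E”.

The flasks give south-west > west > south > east: east 29.6%, south-west 43.2%, west 39.7%, south 35.0%.

    J + G → G + Q (k = 13.0 M⁻¹ s⁻¹)
    E + G + Q → G + X (k = 5.90 M⁻² s⁻¹)
    E + D → Z (k = 0.0430 M⁻¹ s⁻¹)

South-west lets 3.26% of its J out unreacted, less than the 33.6% that the turned question asked for, and (one minus that share) over (one plus N) is 44.0% beside the tank's 43.2%. Left until 100 min, east keeps 4.46% as Q, a drain number of 3.11, larger than the 1.20 of the eta reading.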